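Follow the coupling partner through this flask, not the substrates, before you plan its charges.

| setting | grey | violet | flask |
|---|---|---|---|
| left-handed substrate | 1 M | 0.50 M | 1.0 M |
| right-handed substrate | 1 M | 0.50 M | 1.0 M |
| coupling partner | 2 M | 2 M | 2.00 M |
| free catalyst | 0.60 mM | 0.60 mM | 0.60 mM |
| racemization catalyst | 50 mM | 50 mM | 50 mM |
| remark | the very flask that is asked about, followed so far | run made earlier |  |
| time |  |  | 50 min |

- grey (time / min: left-handed product / %, right-handed product / %): 2.00: 0.9, 0.8; 3.00: 2.5, 0; 5.00: 3.8, 2.4; 8.00: 5.1, 3.2; 10.0: 6.0, 1.5; 15.0: 7.8, 4.0; 25.0: 10.9, 3.5
- violet (time / min: left-handed product / %, right-handed product / %): 1.50: 1.5, 1.3; 2.50: 3.1, 1.9; 4.00: 4.1, 0; 6.00: 6.4, 1.7; 8.00: 4.9, 0; 12.0: 7.9, 0.7; 20.0: 9.5, 3.6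

(each reading ± 1 percentage point)

1. excess of left-handed product over right-handed product in the product at 1.0 min
2. excess of left-handed product over right-handed product in the product at 50 min
3. part of the left-handed substrate and right-handed substrate charged together that has reacted at 50 min

- free catalyst is single-handed; left-handed substrate and right-handed substrate are mirror images of each other, charged as a racemate, each of them at the stated concentration
- an excess is the difference of the two amounts in percent of their sum
- an excess is below zero if the other one leads

Minutes of the meeting on the grey flask, where the talk was of [coupling partner].

The kineticist reported that the two products of the grey run together grew by 0.0104 min⁻¹ of the substrate charge up to 8.00 min, but by 0.00260 min⁻¹ from 15.0 min to 25.0 min. She warned that the later rate rests on a difference of two sums of readings, each reading scattering by 1 percentage point.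

The process chemist said the readings could not separate a loss of free catalyst from a loss of coupling partner, and chose to reckon with the second. Its charge of 2.00 M matches the substrates together, 2.00 M, so a percentage of the substrates is also one of the coupling partner. He treated the loss as pseudo-first-order and solved both ends, taking each rate at the middle of its window. The fall between the windows gave a total loss constant of 0.0865 min⁻¹, and the early rate, carried back to zero time, gave a start constant of 0.0147 min⁻¹.

The chair joined the ends: their quotient is 17.0%, named the coupling share, the part of the coupling partner charged that ends in product. The lifetime of 11.6 min is short against 50 min, so she committed to that share as the reacted part at 50 min.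

The stereochemist saw no drift in the product ratio beyond the scatter, took one excess for both asked times, and read 48.4% from the last reading of each run.

The forecast gave excesses of 45% and 43% and a reacted part of 24%, holding that “racemization seems to keep pace”. The flask gives 65.7%, 65.6% and 12.9%.

    coupling partner + free catalyst + left-handed substrate → free catalyst + left-handed product (k = 0.310 M⁻² s⁻¹)
    coupling partner + free catalyst + right-handed substrate → free catalyst + right-handed product (k = 0.0640 M⁻² s⁻¹)
    left-handed substrate + racemization catalyst ⇌ right-handed substrate + racemization catalyst, rate k3*[racemization catalyst]*[left-handed substrate] forward; the back reaction follows from the equilibrium constant (k = 0.510 M⁻¹ s⁻¹)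
    racemization catalyst → spent catalyst (k = 0.00160 s⁻¹)
    coupling partner → decomposed reagent (k = 0.00140 s⁻¹)

The reacted part of the flask at 50 min, its coupling share, stands 4.1 points below the reckoned 17.0%, with 0.82% of the coupling partner, the limiting reagent, left at 50.0 min against 87% of the left-handed substrate. The neighbour holds 1.5 × 10⁻⁴ M of free catalyst, a quarter of the flask's charge. Scaling the flask's odds of coupling against decomposition, 0.148, by that quarter gives 0.0370, and so a share of 3.57%. The neighbour gives 3.73%.

The data stem from a simulated flask for an exercise, noise included.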